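Assumption: the target SMILES carries no descriptor for the C8–C2' biaryl axis, so the target is taken as the racemic pair of atropisomers and no step is asked to control the axis.

## Analysis of the target

The target (C23H16O8) is an unsymmetrical binaphthoquinone. One half is a 5-hydroxy-3-methoxy-7-methyl-1,4-naphthoquinone (quinone ring A, benzenoid ring B, atoms C1–C8a). It is joined through C8 to C2' of a 5',8'-dihydroxy-3'-methyl-1',4'-naphthoquinone, a naphthazarin unit (quinone ring C, benzenoid ring D). There is no stereogenic carbon; the only stereo element is the C8–C2' axis, flanked by C7–CH3 and the C8a/C1=O peri region on one side and by C1'=O and C3'–CH3 on the other. The sensitive groups are the two quinones, the vinylogous ester C3–OCH3, the peri-hydroxyquinones (chelating, redox-active, base-labile) and the naphthazarin tautomerism, which lets rings C and D exchange roles. The difficulties are the fourfold ortho-substituted bond between two fully oxygenated naphthalenes, the placement of OCH3 at C3 and not C2, the methyl at C7 next to a free C6, and the differentiation of eight oxygens. The strategy rests on ring B: in the sequence C5(OH)–C6(H)–C7(CH3)–C8(aryl), C6 is the only unsubstituted carbon and lies between the oxygen-bearing C5 and the methyl-bearing C7. Deleting C6 and joining C5 to C7 turns ring B into the five-membered ring of a 3-aryl-2-methylindan-1-one, with C5 as the carbonyl carbon, C7 as the α-carbon and C8 as a benzylic sp3 carbon. The hindered axis can therefore be laid down as an ordinary sp3 C–aryl bond and becomes an axis only when ring B aromatises.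

## Retrosynthetic reasoning

24 to 23: the two O–CH3 bonds peri to the quinone carbonyls of rings C/D are cut last. The naphthazarin is the most redox-labile and chelating part, and its peri position allows chelation-directed cleavage that should spare the C3 methoxy group of ring A.

23 to 22: both quinones are traced back to para-dimethoxyarenes. In 22 every oxygen except C5–OH is a methyl ether, so all earlier C–C bond formations work on robust, electron-rich arenes. The forward step must oxidise two rings at once.

22 to 21: C6–H comes from C6–Br. The halogen is the trace left by the one-carbon reagent and is removed by hydrogenolysis.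

21 to 17 and 18: C6 is excised by cutting C5–C6 and C6–C7 and rejoining C5 to C7. This is chosen over cutting the biaryl bond, which would demand a fourfold ortho-substituted aryl–aryl coupling. The forward reaction must deliver one carbon from bromoform 18 to the enol double bond of the silyl enol ether 17 and then enlarge the ring and aromatise it. What is gained is that the axis disappears into the C3–aryl bond of an indane.

17 to 16: the O–Si bond is cut. Indanone 16 has a single α-carbon, so its enol ether can only have the C1=C2 double bond and the position of insertion is fixed.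

16 to 14: the acyl–aryl bond (C5–C4a of the target) is cut. The forward Friedel–Crafts acylation has only one free ortho carbon to attack, C6 of the trimethoxyphenyl ring, because both ortho positions of the naphthyl ring are substituted.

14 to 9 and 12: the C7–C8 bond is cut between the diarylmethyl carbon and the α-carbon of a propanoic acid. The carbinol 9 ionises easily to a cation stabilised by both arenes. The ketene acetal 12 brings C5, C7 and the C7 methyl group as one three-carbon unit at the right oxidation level.

9 to 6 and 7: the future axis C8–C2' is cut as aryllithium plus aldehyde, where four ortho substituents matter little. The aldehyde 7 supplies ring A complete: its 2-, 4- and 5-methoxy groups become C1=O, C3–OCH3 and C4=O, so the 3-methoxy regiochemistry is bought, not made.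

6 to 4, 3 and 1: the methyl group is placed by lithiation between bromine and methoxy in 4, which fixes bromine and methyl on neighbouring carbons without ambiguity. 4 comes from bromination of the symmetric ether 3, and 3 from reductive methylation of naphthazarin 1. The ketene acetal 12 comes from propanoic acid 10.

## Alternatives that were turned down

Alternative 1: Ring A is disconnected by a photochemical ketene benzannulation.
- Forward key step: the biaryl diazoketone 2-diazo-1-[2-methoxy-4-methyl-5-(1,4,5,8-tetramethoxy-3-methylnaphthalen-2-yl)phenyl]ethan-1-one A1 is irradiated with methoxyethyne A2. Wolff rearrangement gives an arylketene, which adds [2+2] to the alkyne; four-electron opening of the cyclobutenone and six-electron closure onto ring B should give 3,5-dimethoxy-7-methyl-8-(1,4,5,8-tetramethoxy-3-methylnaphthalen-2-yl)naphthalen-1-ol A3.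
- For it: four bonds of ring A form in one flask, the ketene–ynol ether polarity fixes OCH3 at C3 and OH at C1, no strong base is used and no halogen has to be removed.
- Against it: A1 already contains the C8–C2' bond, so a threefold ortho-substituted biaryl must first be made by cross-coupling. The six-electron closure must then occur at the one free ortho carbon, directly beside the perpendicular naphthyl group, and it is this step that creates the fully hindered axis. The tetramethoxynaphthalene chromophore absorbs strongly and is photo-oxidisable, and A2 is volatile and unstable. After A3, C4 still has to be oxidised and three peri ethers cleaved.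
- Comparison: Alternative 1 is as strong on the regiochemistry of ring A and stronger in needing no dehalogenation. The chosen strategy offers purely thermal, ionic chemistry, no hindered cross-coupling, and an axis that arises only on aromatisation.

Alternative 2: Ring C is disconnected at C1'–C8a' and C4'–C4a' by a Diels–Alder reaction.
- Forward key step: 3-(4,5,6,8-tetramethoxy-2-methylnaphthalen-1-yl)-4-methyl-2,5-bis(trimethylsilyloxy)furan A4 adds to p-benzoquinone A5. Opening of the oxygen bridge with loss of both silyl groups as the disiloxane should give 5,8-dihydroxy-3-methyl-2-(4,5,6,8-tetramethoxy-2-methylnaphthalen-1-yl)-1,4-naphthoquinone A6.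
- For it: rings C and D appear in one step at the naphthazarin oxidation level with both peri hydroxyls free. No oxidation or demethylation is needed for that half, and the tautomerism makes the regiochemistry irrelevant.
- Against it: A4 derives from an arylsuccinic anhydride whose aryl group is the complete A/B naphthalene attached at C1, between a methyl group and a peri methoxy group. The hard connection is thus only moved to an earlier, equally crowded arylation, and that naphthalene must first be built with regiocontrol. A4 is a very electron-rich, hydrolytically fragile diene, and A5 can oxidise it instead of adding. The later oxidation of ring A and cleavage of the C5 ether must then be done beside a free, chelating, oxidisable naphthazarin.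
- Comparison: Alternative 2 is stronger in end-game economy for the naphthazarin half. The chosen strategy offers a reliable organolithium fragment union and keeps every redox-active ring masked as methyl ethers until the last two steps.

Alternative 3: Ring B is closed by acylation at C4a–C5 instead of by ring enlargement.
- Forward key step: the diaryl ketone (1,4,5,8-tetramethoxy-3-methylnaphthalen-2-yl)(2,4,5-trimethoxyphenyl)methanone A7 undergoes Stobbe condensation with a succinic diester to the half-ester (Z)-3-(methoxycarbonyl)-4-(1,4,5,8-tetramethoxy-3-methylnaphthalen-2-yl)-4-(2,4,5-trimethoxyphenyl)but-3-enoic acid A8. Acetylating dehydration then closes the ring to methyl 4-acetoxy-5,6,8-trimethoxy-1-(1,4,5,8-tetramethoxy-3-methylnaphthalen-2-yl)naphthalene-2-carboxylate A9.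
- For it: the chemistry is classical and carbene-free, the closure has only one free ortho carbon to attack, ring B arrives aromatic with C6–H in place, and A7 is one oxidation away from carbinol 9.
- Against it: the Stobbe enolate must attack a carbonyl flanked by three ortho substituents and deactivated by two electron-rich arenes. Only the alkene isomer with the carboxymethyl group cis to the trimethoxyphenyl ring can cyclise. A9 carries an ester at C7 where the target needs a methyl group, which costs two to three further steps while the C5 acetate is carried along.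
- Comparison: Alternative 3 is as strong on regiochemistry, stronger on precedent for the ring-closing event and needs no dehalogenation. The chosen strategy brings the C7 methyl group in at the correct oxidation level with 12 and completes ring B with a one-carbon reagent, which saves the ester-to-methyl sequence.

Key step: step 9

## Route

Step 1
Reactants: 1 5,8-dihydroxynaphthalene-1,4-dione (naphthazarin)
Product: 3 1,4,5,8-tetramethoxynaphthalene, via naphthalene-1,4,5,8-tetrol 2 (not isolated)
Conditions: Na2S2O4, NaOH, Bu4NBr (cat.), THF–H2O, rt, N2; then (CH3O)2SO2, rt → 40 °C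
Reagents that add atoms: dimethyl sulfate, COS(=O)(=O)OC
Why: Dithionite reduces the quinone to the air-sensitive tetrol 2, whose four phenoxides are O-methylated in the same pot under phase transfer (reductive Williamson etherification).

Step 2
Reactants: 3 1,4,5,8-tetramethoxynaphthalene
Product: 4 2-bromo-1,4,5,8-tetramethoxynaphthalene
Conditions: NBS (1.0 equiv), CH3CN, 0 °C → rt, dark
Reagents that add atoms: N-bromosuccinimide, O=C1CCC(=O)N1Br
Why: Electrophilic aromatic bromination; the four free positions of 3 are equivalent and each is ortho to a methoxy group, and the first bromine deactivates the nucleus enough for one equivalent to stop at 4.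

Step 3
Reactants: 4 2-bromo-1,4,5,8-tetramethoxynaphthalene
Product: 6 2-bromo-1,4,5,8-tetramethoxy-3-methylnaphthalene, via 3-lithio-2-bromo-1,4,5,8-tetramethoxynaphthalene 5 (not isolated)
Conditions: LiN(iPr)2 (1.2 equiv), THF, −78 °C; then CH3I (3 equiv), −78 °C → rt
Reagents that add atoms: iodomethane, CI
Why: Directed ortho-lithiation: C3–H lies between Br and OCH3 and is the most acidic ring hydrogen, and the amide base does not undergo bromine–lithium exchange. At −78 °C the ortho-bromoaryllithium 5 should be methylated before it can lose LiBr, so bromine and methyl end up on adjacent carbons without regiochemical ambiguity.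

Step 4
Reactants: 6 2-bromo-1,4,5,8-tetramethoxy-3-methylnaphthalene; 7 2,4,5-trimethoxybenzaldehyde
Product: 9 rac-(1,4,5,8-tetramethoxy-3-methylnaphthalen-2-yl)(2,4,5-trimethoxyphenyl)methanol, via aryllithium 8 (not isolated)
Conditions: n-BuLi (1.05 equiv), THF, −78 °C; then 7, −78 → 0 °C; H2O
Reagents that add atoms: none
Why: Bromine–lithium exchange followed by 1,2-addition of the aryllithium to the aldehyde; the future biaryl bond is made at an sp3 carbon where the ortho substituents do not block approach. The new stereocenter is formed racemic and is erased in step 9.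

Step 5
Reactants: 10 propanoic acid
Product: 12 1,1-bis(trimethylsilyloxy)prop-1-ene, via dilithium enediolate 11 (not isolated)
Conditions: LiN(iPr)2 (2.2 equiv), THF, 0 °C; then (CH3)3SiCl (2.5 equiv), 0 °C → rt; filtration, distillation
Reagents that add atoms: chlorotrimethylsilane, C[Si](C)(C)Cl
Why: Double deprotonation of the acid and O,O-silylation of the enediolate gives the ketene bis(silyl) acetal, a propanoic acid enolate equivalent that tolerates Lewis acids and releases the free acid on work-up.

Step 6
Reactants: 9 rac-(1,4,5,8-tetramethoxy-3-methylnaphthalen-2-yl)(2,4,5-trimethoxyphenyl)methanol; 12 1,1-bis(trimethylsilyloxy)prop-1-ene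
Product: 14 2-methyl-3-(1,4,5,8-tetramethoxy-3-methylnaphthalen-2-yl)-3-(2,4,5-trimethoxyphenyl)propanoic acid (both racemic diastereomers), via silyl ester 13 (not isolated)
Conditions: 12 (2.5 equiv), (CH3)3SiOSO2CF3 (10 mol %), CH2Cl2, −78 → −20 °C; then 1 M HCl, THF, rt
Reagents that add atoms: none
Why: SN1 substitution of a diarylmethanol (Mukaiyama-type alkylation): the cation stabilised by both electron-rich arenes forms with catalytic silyl triflate and is captured at carbon by the ketene acetal, and the silyl ester 13 is hydrolysed on acidic work-up. The two new stereocenters are uncontrolled and both are erased later (C2 in step 8, C3 in step 9).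

Step 7
Reactants: 14 2-methyl-3-(1,4,5,8-tetramethoxy-3-methylnaphthalen-2-yl)-3-(2,4,5-trimethoxyphenyl)propanoic acid
Product: 16 4,6,7-trimethoxy-2-methyl-3-(1,4,5,8-tetramethoxy-3-methylnaphthalen-2-yl)indan-1-one (cis/trans mixture of racemates), via mixed trifluoroacetic anhydride 15 (not isolated)
Conditions: (CF3CO)2O (3 equiv), CF3CO2H, CH2Cl2, 0 °C → rt
Reagents that add atoms: none
Why: Intramolecular Friedel–Crafts acylation through the mixed anhydride 15; the only free ortho carbon on either aryl group is C6 of the trimethoxyphenyl ring (ortho to OCH3), so only the five-membered ring with the 4,6,7-trimethoxy pattern can close. The halide-free medium avoids demethylative lactonisation by an ortho methoxy group.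

Step 8
Reactants: 16 4,6,7-trimethoxy-2-methyl-3-(1,4,5,8-tetramethoxy-3-methylnaphthalen-2-yl)indan-1-one
Product: 17 rac-4,6,7-trimethoxy-2-methyl-3-(1,4,5,8-tetramethoxy-3-methylnaphthalen-2-yl)-1-(trimethylsilyloxy)-1H-indene (indanone numbering kept; C3 is the sp3 carbon)
Conditions: (CH3)3SiOSO2CF3 (1.3 equiv), Et3N (2.5 equiv), CH2Cl2, 0 °C; pentane, cold NaHCO3 wash, used crude
Reagents that add atoms: trimethylsilyl trifluoromethanesulfonate, C[Si](C)(C)OS(=O)(=O)C(F)(F)F
Why: Soft enolisation and O-silylation of a ketone with a single α-carbon, so only the C1=C2 enol ether can form and both diastereomers of 16 converge; the amine base is too weak to remove the doubly benzylic C3–H.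

Step 9
Reactants: 17 rac-4,6,7-trimethoxy-2-methyl-3-(1,4,5,8-tetramethoxy-3-methylnaphthalen-2-yl)-1-(trimethylsilyloxy)-1H-indene; 18 bromoform
Product: 21 2-bromo-5,7,8-trimethoxy-3-methyl-4-(1,4,5,8-tetramethoxy-3-methylnaphthalen-2-yl)naphthalen-1-ol, via siloxy-dibromocyclopropane 19 (not isolated), via 2-bromo-4H-naphthalen-1-one 20 (not isolated)
Conditions: CHBr3 (2.5 equiv), KOC(CH3)3 (4 equiv, added in portions), hexane–toluene, −20 °C → rt; then 1 M HCl
Reagents that add atoms: none
Why: α-Elimination of bromoform by KOC(CH3)3 gives electrophilic singlet dibromocarbene, which adds in a concerted [2+1] fashion across the C1=C2 enol ether bond of 17, anti to the C3 aryl group, to give 19. The endo bromide of 19 then ionises with disrotatory opening of the old C1–C2 bond, the only allowed mode for a cyclopropane fused to a five-membered ring, and the resulting 2-bromoallyl cation is stabilised as a silyloxocarbenium ion that loses its silyl group to give bromo enone 20. Base removes the doubly benzylic C4–H of 20, and the dienolate is the naphtholate of 21, so aromatisation drives the sequence. The closest known reaction type is the dihalocarbene ring enlargement of cyclic silyl enol ethers to 2-halo-enones and of indenes and indanone silyl enol ethers to 2-halonaphthalenes and 2-halo-1-naphthols. Ring B is not closed by cyclisation but arises by enlargement of the five-membered ring: two σ bonds to the new carbon (C5–C6 and C6–C7 in target numbering) form in the cheletropic addition and the old C5–C7 bond breaks electrocyclically. No stereocenter survives, since the three of 19 and C4 of 20 are erased on aromatisation and the biaryl axis forms as a racemate. The step needs chemoselectivity for the enol ether over the methoxyarenes, secured by its far higher nucleophilicity, and carbene transfer faster than O–Si cleavage or deprotonation at C3, secured by keeping bromoform in excess over a sparingly soluble base added in portions to a cold non-polar medium.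

Step 10
Reactants: 21 2-bromo-5,7,8-trimethoxy-3-methyl-4-(1,4,5,8-tetramethoxy-3-methylnaphthalen-2-yl)naphthalen-1-ol
Product: 22 5,7,8-trimethoxy-3-methyl-4-(1,4,5,8-tetramethoxy-3-methylnaphthalen-2-yl)naphthalen-1-ol
Conditions: H2 (1 atm), 10% Pd/C, NaOAc, EtOAc–CH3OH, rt
Reagents that add atoms: none
Why: Catalytic hydrogenolysis of the aryl C–Br bond with NaOAc as HBr scavenger; methyl ethers, the free naphthol and the biaryl bond are inert under these conditions.

Step 11
Reactants: 22 5,7,8-trimethoxy-3-methyl-4-(1,4,5,8-tetramethoxy-3-methylnaphthalen-2-yl)naphthalen-1-ol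
Product: 23 8-(5,8-dimethoxy-3-methyl-1,4-dioxo-1,4-dihydronaphthalen-2-yl)-5-hydroxy-3-methoxy-7-methylnaphthalene-1,4-dione
Conditions: (NH4)2Ce(NO3)6 (6 equiv), CH3CN–H2O, 0 °C
Reagents that add atoms: water, O
Why: Oxidative demethylation by tetravalent cerium: each para-dimethoxy ring is oxidised through its radical cation, water adds at the ipso carbons and methanol leaves; in ring A the para pair gives the 1,4-quinone and leaves the third methoxy group as the C3 vinylogous ester. In the other half the fully substituted, more electron-rich ring is expected to be oxidised; oxidation of its other ring would give an isomer that converges on 24 in step 12, because naphthazarin tautomers interconvert.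

Step 12
Reactants: 23 8-(5,8-dimethoxy-3-methyl-1,4-dioxo-1,4-dihydronaphthalen-2-yl)-5-hydroxy-3-methoxy-7-methylnaphthalene-1,4-dione
Product: 24 8-(5,8-dihydroxy-3-methyl-1,4-dioxo-1,4-dihydronaphthalen-2-yl)-5-hydroxy-3-methoxy-7-methylnaphthalene-1,4-dione (8'-hydroxy-3-methoxyisodiospyrin)
Conditions: BCl3 (6 equiv), CH2Cl2, −78 → 0 °C; then H2O
Reagents that add atoms: none
Why: Chelation-directed peri demethylation: BCl3 binds the quinone carbonyls of ring C and cleaves the two methyl ethers held in six-membered chelates. The C3 methoxy group can only form a weaker five-membered chelate to a carbonyl already tied up by the peri C5–O–B chelate, so it should survive at low temperature.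

## Compound list

1 | 5,8-dihydroxynaphthalene-1,4-dione (naphthazarin) | O=C1C=CC(=O)c2c(O)ccc(O)c12 | starting material
2 | naphthalene-1,4,5,8-tetrol | Oc1ccc(O)c2c(O)ccc(O)c12 | intermediate
3 | 1,4,5,8-tetramethoxynaphthalene | COc1ccc(OC)c2c(OC)ccc(OC)c12 | intermediate
4 | 2-bromo-1,4,5,8-tetramethoxynaphthalene | COc1cc(Br)c(OC)c2c(OC)ccc(OC)c12 | intermediate
5 | (3-bromo-1,4,5,8-tetramethoxynaphthalen-2-yl)lithium | [Li]c1c(Br)c(OC)c2c(OC)ccc(OC)c2c1OC | intermediate
6 | 2-bromo-1,4,5,8-tetramethoxy-3-methylnaphthalene | Cc1c(Br)c(OC)c2c(OC)ccc(OC)c2c1OC | intermediate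
7 | 2,4,5-trimethoxybenzaldehyde | COc1cc(OC)c(C=O)cc1OC | starting material
8 | (1,4,5,8-tetramethoxy-3-methylnaphthalen-2-yl)lithium | [Li]c1c(C)c(OC)c2c(OC)ccc(OC)c2c1OC | intermediate
9 | rac-(1,4,5,8-tetramethoxy-3-methylnaphthalen-2-yl)(2,4,5-trimethoxyphenyl)methanol (racemic, one enantiomer drawn) | COc1cc(OC)c([C@H](O)c2c(C)c(OC)c3c(OC)ccc(OC)c3c2OC)cc1OC | intermediate
10 | propanoic acid | CCC(=O)O | starting material
11 | dilithium prop-1-ene-1,1-diolate | CC=C(O[Li])O[Li] | intermediate
12 | 1,1-bis(trimethylsilyloxy)prop-1-ene | CC=C(O[Si](C)(C)C)O[Si](C)(C)C | intermediate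
13 | trimethylsilyl 2-methyl-3-(1,4,5,8-tetramethoxy-3-methylnaphthalen-2-yl)-3-(2,4,5-trimethoxyphenyl)propanoate (diastereomer mixture, racemic) | CC(C(=O)O[Si](C)(C)C)C(c1cc(OC)c(OC)cc1OC)c1c(C)c(OC)c2c(OC)ccc(OC)c2c1OC | intermediate
14 | 2-methyl-3-(1,4,5,8-tetramethoxy-3-methylnaphthalen-2-yl)-3-(2,4,5-trimethoxyphenyl)propanoic acid (both racemic diastereomers) | CC(C(=O)O)C(c1cc(OC)c(OC)cc1OC)c1c(C)c(OC)c2c(OC)ccc(OC)c2c1OC | intermediate
15 | mixed anhydride of 14 with trifluoroacetic acid (diastereomer mixture, racemic) | CC(C(=O)OC(=O)C(F)(F)F)C(c1cc(OC)c(OC)cc1OC)c1c(C)c(OC)c2c(OC)ccc(OC)c2c1OC | intermediate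
16 | 4,6,7-trimethoxy-2-methyl-3-(1,4,5,8-tetramethoxy-3-methylnaphthalen-2-yl)indan-1-one (cis/trans mixture of racemates) | CC1C(c2c(C)c(OC)c3c(OC)ccc(OC)c3c2OC)c2c(OC)cc(OC)c(OC)c2C1=O | intermediate
17 | rac-4,6,7-trimethoxy-2-methyl-3-(1,4,5,8-tetramethoxy-3-methylnaphthalen-2-yl)-1-(trimethylsilyloxy)-1H-indene, indanone numbering (racemic, one enantiomer drawn) | C[Si](C)(C)OC1=C(C)[C@H](c2c(C)c(OC)c3c(OC)ccc(OC)c3c2OC)c2c(OC)cc(OC)c(OC)c12 | intermediate
18 | bromoform | BrC(Br)Br | starting material
19 | dibromocyclopropane adduct of 17: CBr2 bridging C1 and C2 of the indane, anti to the C3 aryl group (racemic, one enantiomer drawn) | C[Si](C)(C)O[C@]12C(Br)(Br)[C@@]1(C)[C@H](c3c(C)c(OC)c4c(OC)ccc(OC)c4c3OC)c1c(OC)cc(OC)c(OC)c12 | intermediate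
20 | rac-2-bromo-5,7,8-trimethoxy-3-methyl-4-(1,4,5,8-tetramethoxy-3-methylnaphthalen-2-yl)naphthalen-1(4H)-one (racemic, one enantiomer drawn) | O=C1C(Br)=C(C)[C@H](c2c(C)c(OC)c3c(OC)ccc(OC)c3c2OC)c2c(OC)cc(OC)c(OC)c12 | intermediate
21 | 2-bromo-5,7,8-trimethoxy-3-methyl-4-(1,4,5,8-tetramethoxy-3-methylnaphthalen-2-yl)naphthalen-1-ol (racemic about the biaryl axis) | COc1cc(OC)c2c(-c3c(C)c(OC)c4c(OC)ccc(OC)c4c3OC)c(C)c(Br)c(O)c2c1OC | intermediate
22 | 5,7,8-trimethoxy-3-methyl-4-(1,4,5,8-tetramethoxy-3-methylnaphthalen-2-yl)naphthalen-1-ol (racemic about the biaryl axis) | COc1cc(OC)c2c(-c3c(C)c(OC)c4c(OC)ccc(OC)c4c3OC)c(C)cc(O)c2c1OC | intermediate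
23 | 8-(5,8-dimethoxy-3-methyl-1,4-dioxo-1,4-dihydronaphthalen-2-yl)-5-hydroxy-3-methoxy-7-methylnaphthalene-1,4-dione (racemic about the biaryl axis) | COC1=CC(=O)c2c(C3=C(C)C(=O)c4c(OC)ccc(OC)c4C3=O)c(C)cc(O)c2C1=O | intermediate
24 | 8-(5,8-dihydroxy-3-methyl-1,4-dioxo-1,4-dihydronaphthalen-2-yl)-5-hydroxy-3-methoxy-7-methylnaphthalene-1,4-dione (racemic about the biaryl axis) | COC1=CC(=O)c2c(C3=C(C)C(=O)c4c(O)ccc(O)c4C3=O)c(C)cc(O)c2C1=O | target

## Step count and risks

Total step count: 12. Longest linear sequence: 11 steps (steps 1–4 and 6–12 from 1; step 5 is a one-step side branch).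

Step 9 (key step). Three processes are most likely to go wrong.
- tert-Butoxide may cleave the O–Si bond of 17 before carbene transfer; the free enolate is then only C-alkylated at C2 by the carbene and cannot enlarge.
- A base-induced 1,3-hydrogen shift of the doubly benzylic C3–H would move the double bond to C2=C3 and put the new carbon between the methyl- and aryl-bearing carbons.
- Addition to the crowded tetrasubstituted double bond may be slow, which gives the carbene time to attack the methoxyarenes or the product naphtholate.

Fallback: a base-free two-stage insertion of CH in place of CBr, setting out from 17. Cyclopropanation with Et2Zn/CH2I2 (Simmons–Smith conditions) should give the siloxycyclopropane F1. FeCl3 in DMF opens its internal bond oxidatively to the ring-enlarged 3-chlorotetralone F2. NaOAc in CH3OH eliminates HCl to the 4H-naphthalen-1-one F3, which tautomerises with a trace of acid or base. The fallback comes back to the route at 22, so step 10 falls away.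

Step 7. The risks are acid-induced loss of the trimethoxyphenyl group by ipso protonation (retro-Friedel–Crafts), trifluoroacetylation of a free ring position, and sluggish acylation at a carbon activated by only one ortho methoxy group. Fallback: setting out from 9, the carbinol is used to alkylate 2,2,5-trimethyl-1,3-dioxane-4,6-dione under Sc(OTf)3 catalysis to the quaternary Meldrum's acid derivative F4. Heating F4 with catalytic Sc(OTf)3 in CH3NO2 effects the Friedel–Crafts acylation from the neutral cyclic acylal with loss of acetone and CO2. This comes back to the route at 16 and bypasses 12–15.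

Step 11. The risk is over-oxidation of the free naphthol ring (attack of water para to the hydroxyl at the aryl-bearing carbon, ortho-quinone formation or radical coupling) in competition with oxidative demethylation. Fallback: setting out from 22, acetylation (Ac2O, pyridine, DMAP) gives the naphthyl acetate F5. Oxidation with (NH4)2Ce(NO3)6 then gives the bis-quinone acetate F6, and acid methanolysis (HCl, CH3OH) removes the acetate; the vinylogous ester exchange with methanol is degenerate. This comes back to the route at 23.

Step 12. The risk is loss of the C3 methyl ether (cleavage of the vinylogous ester) along with the peri ethers, or incomplete cleavage if the reaction is kept cold enough to spare it. Fallback: setting out from 23, all three ethers are cleaved with excess BBr3 to the 3-hydroxyquinone F7. Only the vinylogous acid hydroxyl at C3 is then re-etherified by acid-catalysed reaction with methanol (HCl, CH3OH, reflux), since the chelated peri phenols do not react. This comes back to the route at 24.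

## Further compounds

F1 | step 9 | siloxycyclopropane from CH2 addition across C1=C2 of 17, CH2 anti to the C3 aryl group (racemic, one enantiomer drawn) | C[Si](C)(C)O[C@]12C[C@@]1(C)[C@H](c3c(C)c(OC)c4c(OC)ccc(OC)c4c3OC)c1c(OC)cc(OC)c(OC)c12
F2 | step 9 | 3-chloro-5,7,8-trimethoxy-3-methyl-4-(1,4,5,8-tetramethoxy-3-methylnaphthalen-2-yl)-3,4-dihydronaphthalen-1(2H)-one (diastereomer mixture, racemic) | O=C1CC(C)(Cl)C(c2c(C)c(OC)c3c(OC)ccc(OC)c3c2OC)c2c(OC)cc(OC)c(OC)c12
F3 | step 9 | rac-5,7,8-trimethoxy-3-methyl-4-(1,4,5,8-tetramethoxy-3-methylnaphthalen-2-yl)naphthalen-1(4H)-one (racemic, one enantiomer drawn) | O=C1C=C(C)[C@H](c2c(C)c(OC)c3c(OC)ccc(OC)c3c2OC)c2c(OC)cc(OC)c(OC)c12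
F4 | step 7 | rac-2,2,5-trimethyl-5-[(1,4,5,8-tetramethoxy-3-methylnaphthalen-2-yl)(2,4,5-trimethoxyphenyl)methyl]-1,3-dioxane-4,6-dione (racemic, one enantiomer drawn) | CC1(C)OC(=O)C(C)([C@H](c2cc(OC)c(OC)cc2OC)c2c(C)c(OC)c3c(OC)ccc(OC)c3c2OC)C(=O)O1
F5 | step 11 | 5,7,8-trimethoxy-3-methyl-4-(1,4,5,8-tetramethoxy-3-methylnaphthalen-2-yl)naphthalen-1-yl acetate | COc1cc(OC)c2c(-c3c(C)c(OC)c4c(OC)ccc(OC)c4c3OC)c(C)cc(OC(C)=O)c2c1OC
F6 | step 11 | 4-(5,8-dimethoxy-3-methyl-1,4-dioxo-1,4-dihydronaphthalen-2-yl)-7-methoxy-3-methyl-5,8-dioxo-5,8-dihydronaphthalen-1-yl acetate | COC1=CC(=O)c2c(C3=C(C)C(=O)c4c(OC)ccc(OC)c4C3=O)c(C)cc(OC(C)=O)c2C1=O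
F7 | step 12 | 8-(5,8-dihydroxy-3-methyl-1,4-dioxo-1,4-dihydronaphthalen-2-yl)-3,5-dihydroxy-7-methylnaphthalene-1,4-dione | OC1=CC(=O)c2c(C3=C(C)C(=O)c4c(O)ccc(O)c4C3=O)c(C)cc(O)c2C1=O
A1 | alternative 1 | 2-diazo-1-[2-methoxy-4-methyl-5-(1,4,5,8-tetramethoxy-3-methylnaphthalen-2-yl)phenyl]ethan-1-one | [N-]=[N+]=CC(=O)c1cc(-c2c(C)c(OC)c3c(OC)ccc(OC)c3c2OC)c(C)cc1OC
A2 | alternative 1 | methoxyethyne | COC#C
A3 | alternative 1 | 3,5-dimethoxy-7-methyl-8-(1,4,5,8-tetramethoxy-3-methylnaphthalen-2-yl)naphthalen-1-ol | COc1cc(O)c2c(-c3c(C)c(OC)c4c(OC)ccc(OC)c4c3OC)c(C)cc(OC)c2c1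
A4 | alternative 2 | 3-(4,5,6,8-tetramethoxy-2-methylnaphthalen-1-yl)-4-methyl-2,5-bis(trimethylsilyloxy)furan | C[Si](C)(C)Oc1oc(O[Si](C)(C)C)c(C)c1-c1c(C)cc(OC)c2c(OC)c(OC)cc(OC)c12
A5 | alternative 2 | p-benzoquinone | O=C1C=CC(=O)C=C1
A6 | alternative 2 | 5,8-dihydroxy-3-methyl-2-(4,5,6,8-tetramethoxy-2-methylnaphthalen-1-yl)-1,4-naphthoquinone | CC1=C(-c2c(C)cc(OC)c3c(OC)c(OC)cc(OC)c23)C(=O)c2c(O)ccc(O)c2C1=O
A7 | alternative 3 | (1,4,5,8-tetramethoxy-3-methylnaphthalen-2-yl)(2,4,5-trimethoxyphenyl)methanone | O=C(c1cc(OC)c(OC)cc1OC)c1c(C)c(OC)c2c(OC)ccc(OC)c2c1OC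
A8 | alternative 3 | (Z)-3-(methoxycarbonyl)-4-(1,4,5,8-tetramethoxy-3-methylnaphthalen-2-yl)-4-(2,4,5-trimethoxyphenyl)but-3-enoic acid | COC(=O)/C(CC(=O)O)=C(/c1cc(OC)c(OC)cc1OC)c1c(C)c(OC)c2c(OC)ccc(OC)c2c1OC
A9 | alternative 3 | methyl 4-acetoxy-5,6,8-trimethoxy-1-(1,4,5,8-tetramethoxy-3-methylnaphthalen-2-yl)naphthalene-2-carboxylate | COC(=O)c1cc(OC(C)=O)c2c(OC)c(OC)cc(OC)c2c1-c1c(C)c(OC)c2c(OC)ccc(OC)c2c1OC
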